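**Plan**
- Numbering is that of a flavanone: O1, C2–Ph, C3, C4=O, C4a, C5–OMe, C6, C7=O, C8 (diprenyl), C8a. Ring A is the carbocycle and ring C the dihydropyranone. Prenyl = 3-methylbut-2-en-1-yl.
- Enabling feature: ring A is a 6,6-disubstituted cyclohexa-2,4-dienone, with C7=O next to quaternary C8 and oxygen on C5 and C8a. C8 has no hydrogen, so a dienylketene that closes C7–C8 by 6π-electrocyclisation must stop at this dienone and cannot become a phenol.
- Retrosynthetic cuts, in order: C2–phenyl; then O1–C2, C2–C3 and C4–C4a (ring C); then C7–C8, C6–C7 and C4a–C5 (ring A, back to a cyclobutenone and methoxyacetylene); then the cyclobutenone back to diprenylketene and tert-butoxyacetylene.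
- Forward order: malonate → diprenylacetyl chloride → four-membered ring → ring A by a 4π/[2+2]/4π/6π cascade → tert-butyl removed and C4a acetylated → ring C closed as the pyranone → phenyl added.
- Stereochemistry: C2 is the only stereocentre. It is set as (S) in the last step by catalyst control with Pd(OCOCF3)2 and (R)-t-BuPyOX, and no later step can reopen ring C.

Key step: step 7

Assumption: the facial sense of the Pd(OCOCF3)2/PyOX addition is carried over from 3-substituted cyclic enones, where the (S)-ligand leads to the (R)-ketone; the same spatial sense at C2 of a pyranone also reads (R), so the (R)-ligand, (R)-4-tert-butyl-2-(pyridin-2-yl)-4,5-dihydrooxazole, is chosen for (2S).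

**Step 1**
Reactants: 1 diethyl malonate; 2 prenyl bromide (1-bromo-3-methylbut-2-ene)
Product: 3 diethyl 2,2-diprenylmalonate
Conditions: NaH (2.4 equiv), 2 (2.4 equiv), THF–DMF, 0 °C → rt
Reagents that add atoms: none
Why: This is a twofold SN2 malonic ester alkylation, in which the primary allylic bromide reacts fast enough for the second, more hindered alkylation to go to completion; no stereocentre is formed.

**Step 2**
Reactants: 3 diethyl 2,2-diprenylmalonate
Product: 5 diprenylacetic acid (5-methyl-2-(3-methylbut-2-en-1-yl)hex-4-enoic acid), via 2,2-diprenylmalonic acid 4 (not isolated)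
Conditions: KOH, EtOH–H2O, reflux; cold 1 M HCl to pH 2, extract; crude diacid in pyridine, reflux
Reagents that add atoms: potassium hydroxide, [K+].[OH-]
Why: Saponification and decarboxylation of the dialkylmalonic acid through its cyclic transition state complete the malonic ester synthesis, and the pyridine medium keeps the prenyl olefins away from hot free acid so that lactonisation is avoided.

**Step 3**
Reactants: 5 diprenylacetic acid
Product: 6 diprenylacetyl chloride (5-methyl-2-(3-methylbut-2-en-1-yl)hex-4-enoyl chloride)
Conditions: (COCl)2 (1.3 equiv), DMF (cat.), CH2Cl2, 0 °C → rt; volatiles removed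
Reagents that add atoms: oxalyl chloride, O=C(Cl)C(=O)Cl
Why: DMF-catalysed (Vilsmeier-type) acid chloride formation runs at or below room temperature with gaseous by-products only, conditions that trisubstituted olefins routinely tolerate.

**Step 4**
Reactants: 7 trichloroethylene; 8 potassium tert-butoxide
Product: 11 tert-butoxyacetylene, via (E)-1,2-dichlorovinyl tert-butyl ether 9 (not isolated), via lithium tert-butoxyacetylide 10 (not isolated)
Conditions: 8 (1.1 equiv), THF, −60 °C → rt; n-BuLi (2.3 equiv), −78 → −40 °C; H2O, −78 → 0 °C; pentane extract, dried (K2CO3), used cold as an assayed solution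
Reagents that add atoms: none
Why: This is the standard dichlorovinyl ether route to ynol ethers, which accepts tertiary alkoxides: the alkoxide adds anti to dichloroacetylene formed in situ to give 9, and n-BuLi then causes β-elimination and chlorine–lithium exchange to acetylide 10, which the quench protonates.

**Step 5**
Reactants: 6 diprenylacetyl chloride; 11 tert-butoxyacetylene
Product: 13 cyclobutenone (3-tert-butoxy-4,4-diprenylcyclobut-2-en-1-one), via diprenylketene 12 (not isolated)
Conditions: 11 (1.5 equiv), Et3N (1.5 equiv), pentane–THF, slow addition of 6, rt; filtered; SiO2 (1% Et3N)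
Reagents that add atoms: none
Why: Dehydrochlorination gives ketene 12, whose [2+2] cycloaddition with the ynol ether joins the ketene carbonyl carbon to the nucleophilic unsubstituted alkyne carbon and the diprenyl carbon to the oxygen-bearing one; this is the established access to 3-alkoxy-4,4-dialkylcyclobutenones, and the one-carbon tether to each prenyl olefin is too short for internal addition.

**Step 6**
Reactants: 14 chloroacetaldehyde dimethyl acetal
Product: 16 methoxyacetylene, via sodium methoxyacetylide 15 (not isolated)
Conditions: NaNH2 (3.2 equiv), liq. NH3, −33 °C; NH3 evaporated; cold sat. aq. NaCl, −20 °C; distilled (bp 23 °C) into PhMe at −78 °C, used the same day behind a shield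
Reagents that add atoms: none
Why: Base-induced loss of methanol and of HCl followed by deprotonation is the classical alkoxyacetylene preparation from a chloroacetal, and hydrolysis of salt 15 releases the volatile alkyne.

**Step 7**
Reactants: 13 cyclobutenone (3-tert-butoxy-4,4-diprenylcyclobut-2-en-1-one); 16 methoxyacetylene
Product: 20 dienone (5-tert-butoxy-3-methoxy-6,6-diprenylcyclohexa-2,4-dien-1-one), via vinylketene 17 (not isolated), via 4-alkenylcyclobutenone 18 (not isolated), via dienylketene 19 (not isolated)
Conditions: 16 (10 equiv, ca. 3 M in PhMe), BHT (trace), base-washed steel pressure vessel, 115 °C; excess 16 vented; 140 °C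
Reagents that add atoms: none
Why: Conrotatory 4π opening of 13 breaks the bond between its carbonyl carbon and the diprenyl carbon to release vinylketene 17, whose electrophilic ketene carbon (future C7) is attacked by the unsubstituted, nucleophilic carbon of 16 (C6) while its α-carbon (C4a) bonds to the methoxy-bearing carbon (C5), so the [2+2] cycloaddition closes the transient four-membered ring of 18 with a single regiochemistry. A second, reversible 4π opening gives dienylketene 19, and the isomer that holds the ketene and alkenyl groups cis across C5=C4a is drained by a disrotatory 6π-electrocyclisation that joins C7 to the diprenyl carbon C8 and closes ring A. This is the Danheiser cyclobutenone–alkyne annulation in its variant for 4,4-disubstituted cyclobutenones, which ends at the cyclohexa-2,4-dienone because C8 has no hydrogen for tautomerisation to a phenol. No stereocentre remains, since the one in racemic 18 is erased when that ring reopens. The step requires intermolecular capture of 17 to outrun its internal [2+2] addition to the prenyl olefin held cis to the ketene; this is secured by the much higher nucleophilicity of the ynol ether, its tenfold excess at high concentration, and the strain of the bicyclo[3.1.1]heptenone that the internal path would build. Methoxyacetylene has no β-hydrogen for retro-ene decay, and acid-free glassware should keep the tert-butyl enol ether, which ends on C8a, intact.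

**Step 8**
Reactants: 20 dienone (5-tert-butoxy-3-methoxy-6,6-diprenylcyclohexa-2,4-dien-1-one)
Product: 21 enol (5-hydroxy-3-methoxy-6,6-diprenylcyclohexa-2,4-dien-1-one)
Conditions: TFA (10 equiv), CH2Cl2, 0 °C, 20 min; PhMe azeotrope
Reagents that add atoms: none
Why: Acidolysis of the tert-butyl vinylogous ester (E1 loss of isobutene) is far faster at 0 °C than attack on the methyl enol ether or protonation of the prenyl olefins, and the two enol tautomers of 21 are identical, so C4a and C6 become equivalent.

**Step 9**
Reactants: 21 enol (5-hydroxy-3-methoxy-6,6-diprenylcyclohexa-2,4-dien-1-one)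
Product: 23 acetyl enol (4-acetyl-5-hydroxy-3-methoxy-6,6-diprenylcyclohexa-2,4-dien-1-one), via enol acetate 22 (not isolated)
Conditions: Ac2O (1.1 equiv), Et3N (2.5 equiv), DMAP (0.3 equiv), CH2Cl2, 0 °C → 40 °C; cold aq. citric acid wash
Reagents that add atoms: acetic anhydride, CC(=O)OC(C)=O
Why: O-acetylation followed by DMAP-mediated O-to-C acyl migration (the enol ester to 2-acyl-1,3-dione rearrangement) places the acetyl group on C4a, driven by formation of the more acidic chelated enol; the two candidate ring carbons are equivalent in the delocalised enolate, so one product should result.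

**Step 10**
Reactants: 23 acetyl enol (4-acetyl-5-hydroxy-3-methoxy-6,6-diprenylcyclohexa-2,4-dien-1-one)
Product: 25 pyranone (5-methoxy-8,8-diprenyl-4H-chromene-4,7(8H)-dione), via enaminone 24 (not isolated)
Conditions: Me2NCH(OMe)2 (2 equiv), PhMe, 80 °C; concentrated; TsOH·H2O (1.1 equiv), CH2Cl2, rt
Reagents that add atoms: N,N-dimethylformamide dimethyl acetal, COC(OC)N(C)C
Why: Condensation of the acetyl CH3 to the enaminone and acid-promoted 6-endo addition–elimination by the C8a hydroxyl form the standard enaminone chromone synthesis, which is also known for acetylated vinylogous acids such as dehydroacetic acid; only O8a can reach the new carbon, and one equivalent of acid ties up dimethylamine before it can displace the C5 methoxy group.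

**Step 11**
Reactants: 25 pyranone (5-methoxy-8,8-diprenyl-4H-chromene-4,7(8H)-dione); 26 phenylboronic acid
Product: 27 griffinone A, (2S)-5-methoxy-2-phenyl-8,8-diprenyl-2,3-dihydro-4H-chromene-4,7(8H)-dione
Conditions: 26 (2 equiv), Pd(OCOCF3)2 (5 mol %), (R)-t-BuPyOX (6 mol %), NH4PF6 (30 mol %), H2O (5 equiv), ClCH2CH2Cl, 40 °C; neutral work-up
Reagents that add atoms: none
Why: In this asymmetric conjugate addition of an arylboronic acid under cationic divalent palladium–pyridine-oxazoline catalysis, established for chromones, the phenylpalladium species inserts at the only unsubstituted acceptor carbon (C2, since C5 and C8a are fully substituted), the tert-butyl group of the (R)-ligand shields one face so that phenyl should arrive on the face giving (2S), and protonolysis of the palladium enolate in a non-basic medium should avoid retro-oxa-Michael racemisation.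

**Compound list**
1 | diethyl malonate | CCOC(=O)CC(=O)OCC | starting material
2 | prenyl bromide (1-bromo-3-methylbut-2-ene) | CC(C)=CCBr | starting material
3 | diethyl 2,2-diprenylmalonate | CCOC(=O)C(CC=C(C)C)(CC=C(C)C)C(=O)OCC | intermediate
4 | 2,2-diprenylmalonic acid | OC(=O)C(CC=C(C)C)(CC=C(C)C)C(=O)O | intermediate
5 | diprenylacetic acid (5-methyl-2-(3-methylbut-2-en-1-yl)hex-4-enoic acid) | OC(=O)C(CC=C(C)C)CC=C(C)C | intermediate
6 | diprenylacetyl chloride | ClC(=O)C(CC=C(C)C)CC=C(C)C | intermediate
7 | trichloroethylene | ClC=C(Cl)Cl | starting material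
8 | potassium tert-butoxide | CC(C)(C)[O-].[K+] | starting material
9 | (E)-1,2-dichlorovinyl tert-butyl ether | CC(C)(C)O/C(Cl)=C\Cl | intermediate
10 | lithium tert-butoxyacetylide | CC(C)(C)OC#C[Li] | intermediate
11 | tert-butoxyacetylene | CC(C)(C)OC#C | intermediate
12 | diprenylketene (5-methyl-2-(3-methylbut-2-en-1-yl)hexa-1,4-dien-1-one) | O=C=C(CC=C(C)C)CC=C(C)C | intermediate
13 | 3-tert-butoxy-4,4-diprenylcyclobut-2-en-1-one | CC(C)(C)OC1=CC(=O)C1(CC=C(C)C)CC=C(C)C | intermediate
14 | chloroacetaldehyde dimethyl acetal (2-chloro-1,1-dimethoxyethane) | COC(CCl)OC | starting material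
15 | sodium methoxyacetylide | COC#C[Na] | intermediate
16 | methoxyacetylene | COC#C | intermediate
17 | vinylketene, 3-tert-butoxy-7-methyl-4-(3-methylbut-2-en-1-yl)octa-1,3,6-trien-1-one | O=C=CC(OC(C)(C)C)=C(CC=C(C)C)CC=C(C)C | intermediate
18 | 4-alkenylcyclobutenone, 4-[1-tert-butoxy-5-methyl-2-(3-methylbut-2-en-1-yl)hexa-1,4-dien-1-yl]-3-methoxycyclobut-2-en-1-one (racemic) | COC1=CC(=O)C1C(OC(C)(C)C)=C(CC=C(C)C)CC=C(C)C | intermediate
19 | dienylketene, (3E)-5-tert-butoxy-3-methoxy-9-methyl-6-(3-methylbut-2-en-1-yl)deca-1,3,5,8-tetraen-1-one | O=C=C/C(OC)=C\C(OC(C)(C)C)=C(CC=C(C)C)CC=C(C)C | intermediate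
20 | 5-tert-butoxy-3-methoxy-6,6-diprenylcyclohexa-2,4-dien-1-one | COC1=CC(=O)C(CC=C(C)C)(CC=C(C)C)C(OC(C)(C)C)=C1 | intermediate
21 | 5-hydroxy-3-methoxy-6,6-diprenylcyclohexa-2,4-dien-1-one | COC1=CC(=O)C(CC=C(C)C)(CC=C(C)C)C(O)=C1 | intermediate
22 | 5-acetoxy-3-methoxy-6,6-diprenylcyclohexa-2,4-dien-1-one | COC1=CC(=O)C(CC=C(C)C)(CC=C(C)C)C(OC(C)=O)=C1 | intermediate
23 | 4-acetyl-5-hydroxy-3-methoxy-6,6-diprenylcyclohexa-2,4-dien-1-one | COC1=CC(=O)C(CC=C(C)C)(CC=C(C)C)C(O)=C1C(C)=O | intermediate
24 | 4-[(E)-3-(dimethylamino)acryloyl]-5-hydroxy-3-methoxy-6,6-diprenylcyclohexa-2,4-dien-1-one | COC1=CC(=O)C(CC=C(C)C)(CC=C(C)C)C(O)=C1C(=O)/C=C/N(C)C | intermediate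
25 | 5-methoxy-8,8-diprenyl-4H-chromene-4,7(8H)-dione | COC1=CC(=O)C(CC=C(C)C)(CC=C(C)C)C2=C1C(=O)C=CO2 | intermediate
26 | phenylboronic acid | OB(O)c1ccccc1 | starting material
27 | griffinone A, (2S)-5-methoxy-2-phenyl-8,8-diprenyl-2,3-dihydro-4H-chromene-4,7(8H)-dione | COC1=CC(=O)C(CC=C(C)C)(CC=C(C)C)C2=C1C(=O)C[C@@H](c1ccccc1)O2 | target

**Totals**
Total step count: 11.
Longest linear sequence: 9 (steps 1, 2, 3, 5, 7, 8, 9, 10, 11). Steps 4 and 6 are one-step side branches.

**Steps most likely to fail**

Step 7.
- What may go wrong: the vinylketene may be consumed by internal [2+2] addition to the neighbouring prenyl olefin. The volatile alkyne may oligomerise before the donor-stabilised cyclobutenone opens. The inward rotation of the bulky alkenyl group that the productive second opening needs may be slow. Isobutene may be lost at the upper temperature.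
- Fallback: ring A is taken from an arene by dearomatisation instead, setting out from prenyl bromide 2.
- Purchased 2',4'-dihydroxy-6'-methoxyacetophenone (CC(=O)c1c(O)cc(O)cc1OC) is C-alkylated between its two hydroxyl groups (KOH, H2O–MeOH, 0 °C) to give 1-[2,4-dihydroxy-6-methoxy-3-(3-methylbut-2-en-1-yl)phenyl]ethan-1-one F1.
- A second alkylation with 2 at the same carbon (aq. KOH, 0 °C → rt) breaks the aromaticity. This is the known gem-dialkylation of acylphloroglucinols, and it delivers 23, where the route is rejoined before step 10.

Step 11.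
- What may go wrong: the water needed for turnover may open the electrophilic pyranone hydrolytically. Facial selectivity may be poor on an acceptor that is not benzo-fused. Enantiopurity may erode through reversible retro-oxa-Michael opening of ring C, whose leaving group is a vinylogous carboxylate.
- Fallback: the stereocentre is bought and ring C is closed by SN2 displacement, setting out from 21.
- Purchased ethyl (R)-3-hydroxy-3-phenylpropanoate is silylated (TBSCl, imidazole, DMF) to ethyl (R)-3-(tert-butyldimethylsilyloxy)-3-phenylpropanoate F2.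
- F2 is saponified (LiOH, THF–H2O) to (R)-3-(tert-butyldimethylsilyloxy)-3-phenylpropanoic acid F3.
- DCC/DMAP coupling of F3 with 21, with the same O-to-C acyl migration as in step 9, gives 4-[(R)-3-(tert-butyldimethylsilyloxy)-3-phenylpropanoyl]-5-hydroxy-3-methoxy-6,6-diprenylcyclohexa-2,4-dien-1-one F4.
- HF·pyridine frees 5-hydroxy-4-[(R)-3-hydroxy-3-phenylpropanoyl]-3-methoxy-6,6-diprenylcyclohexa-2,4-dien-1-one F5.
- An intramolecular Mitsunobu reaction (PPh3, DIAD, THF, 0 °C), with the acidic C8a enol as nucleophile, closes O1–C2 with inversion from (R) to (S) and arrives at 27.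

Step 5.
- What may go wrong: dehydrochlorination of the hindered α,α-dialkyl acid chloride may be sluggish at the low temperature required by the heat-sensitive tert-butyl ynol ether, which loses isobutene by retro-ene reaction. The slowly formed ketene may also be diverted by self-condensation.
- Fallback: a robust ynol ether is used and the oxygen substituent is exchanged afterwards, setting out from 6.
- Commercial ethoxyacetylene and Et3N in warm hexane–PhMe (60 °C) give 3-ethoxy-4,4-diprenylcyclobut-2-en-1-one F6.
- Dilute HCl in THF hydrolyses F6 to 3-hydroxy-4,4-diprenylcyclobut-2-en-1-one F7, the enol of the symmetric 1,3-dione.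
- O-tert-butylation of this vinylogous acid with N,N-dimethylformamide di-tert-butyl acetal (PhMe, 80 °C) returns to 13.

**Further compounds**
F1 | step 7 | 1-[2,4-dihydroxy-6-methoxy-3-(3-methylbut-2-en-1-yl)phenyl]ethan-1-one | CC(=O)c1c(O)c(CC=C(C)C)c(O)cc1OC
F2 | step 11 | ethyl (R)-3-(tert-butyldimethylsilyloxy)-3-phenylpropanoate | CCOC(=O)C[C@H](c1ccccc1)O[Si](C)(C)C(C)(C)C
F3 | step 11 | (R)-3-(tert-butyldimethylsilyloxy)-3-phenylpropanoic acid | OC(=O)C[C@H](c1ccccc1)O[Si](C)(C)C(C)(C)C
F4 | step 11 | 4-[(R)-3-(tert-butyldimethylsilyloxy)-3-phenylpropanoyl]-5-hydroxy-3-methoxy-6,6-diprenylcyclohexa-2,4-dien-1-one | COC1=CC(=O)C(CC=C(C)C)(CC=C(C)C)C(O)=C1C(=O)C[C@H](c1ccccc1)O[Si](C)(C)C(C)(C)C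
F5 | step 11 | 5-hydroxy-4-[(R)-3-hydroxy-3-phenylpropanoyl]-3-methoxy-6,6-diprenylcyclohexa-2,4-dien-1-one | COC1=CC(=O)C(CC=C(C)C)(CC=C(C)C)C(O)=C1C(=O)C[C@H](c1ccccc1)O
F6 | step 5 | 3-ethoxy-4,4-diprenylcyclobut-2-en-1-one | CCOC1=CC(=O)C1(CC=C(C)C)CC=C(C)C
F7 | step 5 | 3-hydroxy-4,4-diprenylcyclobut-2-en-1-one | OC1=CC(=O)C1(CC=C(C)C)CC=C(C)C
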